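Cuts: (1) the ring-A bond between the CH(OO) carbon of the 1,2-dioxane (ring B, C6) and the methyl-bearing sp2 carbon of the Z-alkene; (2) the Cβ–Cγ bond and the acyl–O bond of the α-methylene-γ-butyrolactone (ring C); (3) both C–O bonds of the peroxide bridge.
Enabling feature: C6 of ring B belongs to rings A and B at once, carries a peroxide oxygen and is allylic. At the peroxyacetal level (OMe helper) it ionises to a cyclic peroxycarbenium ion, and its neighbour in ring A can carry SiMe3 as a vinyl-anion equivalent. Both helpers leave together as MeOSiMe3 in the ring closure itself.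
Forward order: ring B first (farnesol-derived epoxy acetal plus H2O2), then ring C (allylboration–lactonisation, which also joins the two fragments). Ring A, the 14-membered carbocycle, comes last, by a vinylsilane-terminated peroxycarbenium cyclisation that gives the target directly.
Stereochemistry: CH–OAc and quaternary C–OO come from one Shi epoxidation (retention and inversion on perhydrolysis). The two lactone carbons come from boronate geometry (cis) and a chiral phosphoric acid (absolute sense). The dioxane CH comes from axial, tether-matched attack on the half-chair cation. The E-alkene comes from farnesol, the Z-alkene from a ring-enforced trans-hydrosilylation and retentive ipso-substitution.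

Key step: step 17

Assumption: the configuration at the methoxy-bearing peroxyacetal carbon is left undefined because this carbon becomes planar in the ring closure, and the facial sense of the chiral phosphoric acid (Re-face attack with the R catalyst) is taken from the accepted transition-state model.

Step 1
Reactants: 1 (2E,6E)-farnesol
Product: 2 (2E,6E)-farnesyl acetate
Conditions: Ac2O, pyridine, DMAP (cat.), CH2Cl2, 0 °C to rt
Reagents that add atoms: acetic anhydride CC(=O)OC(C)=O
Why: DMAP-catalysed O-acylation of a primary allylic alcohol, whose acetate later deactivates the neighbouring alkene towards electrophilic oxidants.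

Step 2
Reactants: 2 (2E,6E)-farnesyl acetate
Product: 4 (2E,6E)-10,11-epoxyfarnesyl acetate (racemic epoxide), via bromohydrin 3 (not isolated)
Conditions: NBS, THF–H2O, 0 °C; crude 3, DBU, CH2Cl2, rt
Reagents that add atoms: water O
Why: Terminal-selective bromohydrin formation of a polyprenyl acetate in aqueous medium (the coiled chain exposes the terminal alkene and the allylic acetate deactivates the proximal one), followed by Williamson-type epoxide closure; the new stereocentre is racemic and is destroyed in step 3.

Step 3
Reactants: 4 (2E,6E)-10,11-epoxyfarnesyl acetate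
Product: 5 (2E,6E)-3,7-dimethyl-10-oxodeca-2,6-dien-1-yl acetate
Conditions: H5IO6, THF–Et2O, 0 °C
Reagents that add atoms: none
Why: Periodic acid hydrolyses the epoxide to the glycol and cleaves it (Malaprade-type cleavage) without touching the two remaining trisubstituted alkenes.

Step 4
Reactants: 5 (2E,6E)-3,7-dimethyl-10-oxodeca-2,6-dien-1-yl acetate
Product: 6 (2E,6E)-10,10-dimethoxy-3,7-dimethyldeca-2,6-dien-1-yl acetate
Conditions: HC(OMe)3, PPTS (cat.), MeOH, rt
Reagents that add atoms: trimethyl orthoformate COC(OC)OC
Why: Acid-catalysed acetalisation with an orthoester as water scavenger shields the aldehyde from Oxone and base and pre-installs the methoxy group of the later peroxyacetal.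

Step 5
Reactants: 6 (2E,6E)-10,10-dimethoxy-3,7-dimethyldeca-2,6-dien-1-yl acetate
Product: 7 (2E)-5-[(2S,3S)-3-(3,3-dimethoxypropyl)-3-methyloxiran-2-yl]-3-methylpent-2-en-1-yl acetate
Conditions: L-fructose-derived Shi ketone (cat.), Oxone (2KHSO5·KHSO4·K2SO4), K2CO3, n-Bu4NHSO4 (cat.), MeCN–dimethoxymethane, aq. Na2B4O7/Na2EDTA buffer, 0 °C
Reagents that add atoms: potassium peroxymonosulfate (active component of Oxone) [K+].[O-]S(=O)(=O)OO
Why: In this Shi epoxidation the chiral dioxirane attacks the electron-richer C6=C7 alkene through the spiro transition state while the allylic-acetate alkene stays deactivated, and the L-fructose-derived ketone should give the (S,S)-epoxide that fixes the later carbinol carbon and, after inversion, the quaternary carbon.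

Step 6
Reactants: 7 (2E)-5-[(2S,3S)-3-(3,3-dimethoxypropyl)-3-methyloxiran-2-yl]-3-methylpent-2-en-1-yl acetate
Product: 9 (2E,6S)-6-hydroxy-6-[(3R)-6-methoxy-3-methyl-1,2-dioxan-3-yl]-3-methylhex-2-en-1-yl acetate, via hydroperoxide 8 (not isolated)
Conditions: H2O2 (anhydrous, in Et2O, excess), H3PMo12O40 (cat.), Et2O, rt; aqueous wash; then PPTS (cat.), MeOH, rt
Reagents that add atoms: hydrogen peroxide OO
Why: In this molybdenum-catalysed perhydrolysis of a trisubstituted epoxide H2O2 attacks the tertiary carbon from the rear (inversion there, retention at the secondary carbinol carbon), and the tertiary hydroperoxide then exchanges one acetal methoxy group under acid catalysis, favoured over the secondary alcohol by the higher affinity of hydroperoxides for carbonyl-level carbon, to close the six-membered peroxyacetal as an inconsequential mixture of anomers.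

Step 7
Reactants: 9 (2E,6S)-6-hydroxy-6-[(3R)-6-methoxy-3-methyl-1,2-dioxan-3-yl]-3-methylhex-2-en-1-yl acetate
Product: 10 (2E,6S)-6-[(3R)-6-methoxy-3-methyl-1,2-dioxan-3-yl]-3-methylhex-2-ene-1,6-diol
Conditions: K2CO3 (cat.), MeOH, 0 °C
Reagents that add atoms: none
Why: Mild carbonate-catalysed transesterification removes the primary allylic acetate, and the dialkyl peroxyacetal has no acidic hydrogen that would trigger base-induced O–O cleavage under these conditions.

Step 8
Reactants: 10 (2E,6S)-6-[(3R)-6-methoxy-3-methyl-1,2-dioxan-3-yl]-3-methylhex-2-ene-1,6-diol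
Product: 11 (2E,6S)-6-hydroxy-6-[(3R)-6-methoxy-3-methyl-1,2-dioxan-3-yl]-3-methylhex-2-enal
Conditions: MnO2, CH2Cl2, rt
Reagents that add atoms: none
Why: MnO2 oxidises only the allylic primary alcohol, leaving the hindered secondary carbinol, the peroxide and the E geometry unchanged.

Step 9
Reactants: 11 (2E,6S)-6-hydroxy-6-[(3R)-6-methoxy-3-methyl-1,2-dioxan-3-yl]-3-methylhex-2-enal
Product: 12 (1S,4E)-1-[(3R)-6-methoxy-3-methyl-1,2-dioxan-3-yl]-4-methyl-6-oxohex-4-en-1-yl acetate
Conditions: Ac2O, pyridine, DMAP (cat.), CH2Cl2, rt
Reagents that add atoms: acetic anhydride CC(=O)OC(C)=O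
Why: DMAP-catalysed acetylation installs the acetate of the target on the hindered secondary alcohol with retention and removes the only hydroxyl group that could capture the later cation.

Step 10
Reactants: 13 pent-3-yn-1-ol
Product: 15 2,2,3-trimethyl-5,6-dihydro-2H-1,2-oxasiline, via silyl ether 14 (not isolated)
Conditions: (HMe2Si)2NH, neat, rt to 60 °C; volatiles removed; [Cp*Ru(MeCN)3]PF6 (cat.), CH2Cl2, rt
Reagents that add atoms: 1,1,3,3-tetramethyldisilazane C[SiH](C)N[SiH](C)C
Why: Alcohol silylation is followed by ruthenium-catalysed intramolecular trans-hydrosilylation (6-endo-dig), in which the tether delivers silicon to the distal, methyl-bearing alkyne carbon and the six-membered ring allows only the geometry with silicon cis to the CH2 chain.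

Step 11
Reactants: 15 2,2,3-trimethyl-5,6-dihydro-2H-1,2-oxasiline
Product: 16 (Z)-4-(trimethylsilyl)pent-3-en-1-ol
Conditions: MeLi, Et2O, 0 °C; then H2O
Reagents that add atoms: methyllithium [Li]C
Why: Nucleophilic substitution at silicon opens the cyclic siloxane and gives the trimethylsilyl alkene with unchanged alkene geometry.

Step 12
Reactants: 16 (Z)-4-(trimethylsilyl)pent-3-en-1-ol
Product: 17 (Z)-4-(trimethylsilyl)pent-3-enal
Conditions: Dess–Martin periodinane, CH2Cl2, 0 °C to rt; used without delay
Reagents that add atoms: none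
Why: Dess–Martin oxidation is mild and nearly neutral, so the β,γ-unsaturated aldehyde should be obtained without migration of the double bond into conjugation.

Step 13
Reactants: 17 (Z)-4-(trimethylsilyl)pent-3-enal
Product: 18 methyl (5Z)-3-hydroxy-2-methylidene-6-(trimethylsilyl)hept-5-enoate (racemic)
Conditions: methyl acrylate (excess), DABCO, rt
Reagents that add atoms: methyl acrylate C=CC(=O)OC
Why: This is a Morita–Baylis–Hillman reaction of an aliphatic aldehyde, and the new carbinol centre is racemic and is erased in step 15.

Step 14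
Reactants: 18 methyl (5Z)-3-hydroxy-2-methylidene-6-(trimethylsilyl)hept-5-enoate
Product: 19 methyl (5Z)-3-acetoxy-2-methylidene-6-(trimethylsilyl)hept-5-enoate
Conditions: Ac2O, pyridine, CH2Cl2, 0 °C
Reagents that add atoms: acetic anhydride CC(=O)OC(C)=O
Why: O-Acetylation turns the allylic alcohol into a leaving group for π-allyl formation.

Step 15
Reactants: 19 methyl (5Z)-3-acetoxy-2-methylidene-6-(trimethylsilyl)hept-5-enoate
Product: 20 methyl (2E,5Z)-2-[(4,4,5,5-tetramethyl-1,3,2-dioxaborolan-2-yl)methyl]-6-(trimethylsilyl)hepta-2,5-dienoate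
Conditions: B2pin2, Pd2(dba)3 (cat.), toluene, 50 °C
Reagents that add atoms: bis(pinacolato)diboron CC1(C)OB(OC1(C)C)B1OC(C)(C)C(C)(C)O1
Why: Miyaura-type borylation of a Morita–Baylis–Hillman acetate proceeds through the π-allyl complex formed by zerovalent palladium, with boron delivered to the unsubstituted terminus and the more stable trisubstituted enoate (chain trans to the ester, cis to CH2B) formed.

Step 16
Reactants: 12 (1S,4E)-1-[(3R)-6-methoxy-3-methyl-1,2-dioxan-3-yl]-4-methyl-6-oxohex-4-en-1-yl acetate; 20 methyl (2E,5Z)-2-[(4,4,5,5-tetramethyl-1,3,2-dioxaborolan-2-yl)methyl]-6-(trimethylsilyl)hepta-2,5-dienoate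
Product: 22 (1S,4E)-1-[(3R)-6-methoxy-3-methyl-1,2-dioxan-3-yl]-4-methyl-5-{(2S,3S)-4-methylidene-5-oxo-3-[(2Z)-3-(trimethylsilyl)but-2-en-1-yl]oxolan-2-yl}pent-4-en-1-yl acetate, via borate 21 (not isolated)
Conditions: (R)-TRIP [(R)-3,3'-bis(2,4,6-triisopropylphenyl)-1,1'-binaphthyl-2,2'-diyl hydrogen phosphate] (cat.), 4 Å molecular sieves, toluene, 0 °C to rt; then PPTS (cat.), CH2Cl2, rt
Reagents that add atoms: none
Why: In this chiral-phosphoric-acid-catalysed allylboration with lactonisation the closed Zimmerman–Traxler chair turns the boronate geometry (chain cis to CH2B, hence pseudo-axial) into the syn adduct and thus the cis-lactone, the catalyst, hydrogen-bonded to a boronate oxygen and the formyl hydrogen, should expose the Re face of the enal and so set (S) at the carbinol carbon and (S) at its neighbour, and the alkoxide then expels methoxide from the ester.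

Step 17
Reactants: 22 (1S,4E)-1-[(3R)-6-methoxy-3-methyl-1,2-dioxan-3-yl]-4-methyl-5-{(2S,3S)-4-methylidene-5-oxo-3-[(2Z)-3-(trimethylsilyl)but-2-en-1-yl]oxolan-2-yl}pent-4-en-1-yl acetate
Product: 24 denticulatolide, via peroxycarbenium triflate 23 (not isolated)
Conditions: Me3SiOSO2CF3 (TMSOTf), 2,6-di-tert-butyl-4-methylpyridine, CH2Cl2, high dilution (slow addition of 22), −78 to −40 °C
Reagents that add atoms: none
Why: Proposed new method: TMSOTf silylates the exocyclic methoxy group (the most basic oxygen) of the peroxyacetal and expels MeOSiMe3 to give the six-membered cyclic peroxycarbenium ion 23, whose carbon is attacked by the silicon-bearing sp2 carbon of the (Z)-vinylsilane, and the resulting β-silyl cation loses Me3Si+ (regenerating TMSOTf) after least-motion rotation, so that carbon replaces silicon with retention and the Z-trisubstituted alkene results. The closest known reaction types are the Lewis-acid-mediated Hosomi–Sakurai-type C–C bond formation of 3-alkoxy-1,2-dioxanes and -dioxolanes with allylsilanes, enol silanes and simple alkenes, the acetal–vinylsilane cyclisation, and macrocyclic Prins and Sakurai closures of ordinary oxocarbenium ions; new here are the vinylsilane as partner of a peroxycarbenium ion and the ring size. Only the 14-membered carbocycle is closed, 14-exo-trig with respect to the C=O+ bond (the oxygen stays outside the new ring) and endocyclic with respect to the vinylsilane (both alkene carbons end up in the ring). The new stereocentre is controlled by the quaternary dioxane carbon: in the half-chair cation the larger CH(OAc) chain lies pseudo-equatorial, and stereoelectronically preferred axial attack through a chair-like transition state places the incoming carbon cis to that chain (the 1,4-cis preference of six-membered oxocarbenium ions), which is also the face that the ten-atom tether starting from that chain reaches without strain. The step needs exocyclic rather than endocyclic C–O ionisation (endocyclic opening is reversible because the hydroperoxide stays tethered), ionisation of the peroxyacetal rather than of the allylic lactone C–O bond or the acetate (low temperature), attack by the vinylsilane rather than by the other C=C bonds (β-silicon effect; the second trisubstituted alkene is deactivated by the lactone oxygen and would give a nine-membered ring, and the methylene lactone is electron-poor), and cyclisation rather than oligomerisation or protodesilylation (slow addition at high dilution, hindered pyridine base).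

Compound list
1 | (2E,6E)-farnesol | OC/C=C(\C)CC/C=C(\C)CCC=C(C)C | starting material
2 | (2E,6E)-farnesyl acetate | CC(=O)OC/C=C(\C)CC/C=C(\C)CCC=C(C)C | intermediate
3 | (2E,6E)-10-bromo-11-hydroxy-3,7,11-trimethyldodeca-2,6-dien-1-yl acetate (racemic bromohydrin, not isolated) | CC(=O)OC/C=C(\C)CC/C=C(\C)CCC(Br)C(C)(C)O | intermediate
4 | (2E,6E)-10,11-epoxyfarnesyl acetate (racemic epoxide) | CC(=O)OC/C=C(\C)CC/C=C(\C)CCC1OC1(C)C | intermediate
5 | (2E,6E)-3,7-dimethyl-10-oxodeca-2,6-dien-1-yl acetate | CC(=O)OC/C=C(\C)CC/C=C(\C)CCC=O | intermediate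
6 | (2E,6E)-10,10-dimethoxy-3,7-dimethyldeca-2,6-dien-1-yl acetate | CC(=O)OC/C=C(\C)CC/C=C(\C)CCC(OC)OC | intermediate
7 | (2E)-5-[(2S,3S)-3-(3,3-dimethoxypropyl)-3-methyloxiran-2-yl]-3-methylpent-2-en-1-yl acetate | CC(=O)OC/C=C(\C)CC[C@@H]1O[C@@]1(C)CCC(OC)OC | intermediate
8 | (2E,6S,7R)-7-hydroperoxy-6-hydroxy-10,10-dimethoxy-3,7-dimethyldec-2-en-1-yl acetate (not isolated) | CC(=O)OC/C=C(\C)CC[C@H](O)[C@](C)(OO)CCC(OC)OC | intermediate
9 | (2E,6S)-6-hydroxy-6-[(3R)-6-methoxy-3-methyl-1,2-dioxan-3-yl]-3-methylhex-2-en-1-yl acetate (anomers) | CC(=O)OC/C=C(\C)CC[C@H](O)[C@@]1(C)CCC(OC)OO1 | intermediate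
10 | (2E,6S)-6-[(3R)-6-methoxy-3-methyl-1,2-dioxan-3-yl]-3-methylhex-2-ene-1,6-diol | OC/C=C(\C)CC[C@H](O)[C@@]1(C)CCC(OC)OO1 | intermediate
11 | (2E,6S)-6-hydroxy-6-[(3R)-6-methoxy-3-methyl-1,2-dioxan-3-yl]-3-methylhex-2-enal | O=C/C=C(\C)CC[C@H](O)[C@@]1(C)CCC(OC)OO1 | intermediate
12 | (1S,4E)-1-[(3R)-6-methoxy-3-methyl-1,2-dioxan-3-yl]-4-methyl-6-oxohex-4-en-1-yl acetate | O=C/C=C(\C)CC[C@H](OC(C)=O)[C@@]1(C)CCC(OC)OO1 | intermediate
13 | pent-3-yn-1-ol | CC#CCCO | starting material
14 | dimethyl(pent-3-yn-1-yloxy)silane (not isolated) | CC#CCCO[SiH](C)C | intermediate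
15 | 2,2,3-trimethyl-5,6-dihydro-2H-1,2-oxasiline | CC1=CCCO[Si]1(C)C | intermediate
16 | (Z)-4-(trimethylsilyl)pent-3-en-1-ol | C[Si](C)(C)/C(C)=C\CCO | intermediate
17 | (Z)-4-(trimethylsilyl)pent-3-enal | C[Si](C)(C)/C(C)=C\CC=O | intermediate
18 | methyl (5Z)-3-hydroxy-2-methylidene-6-(trimethylsilyl)hept-5-enoate (racemic) | C=C(C(=O)OC)C(O)C/C=C(/C)[Si](C)(C)C | intermediate
19 | methyl (5Z)-3-acetoxy-2-methylidene-6-(trimethylsilyl)hept-5-enoate (racemic) | C=C(C(=O)OC)C(OC(C)=O)C/C=C(/C)[Si](C)(C)C | intermediate
20 | methyl (2E,5Z)-2-[(4,4,5,5-tetramethyl-1,3,2-dioxaborolan-2-yl)methyl]-6-(trimethylsilyl)hepta-2,5-dienoate | COC(=O)/C(CB1OC(C)(C)C(C)(C)O1)=C/C/C=C(/C)[Si](C)(C)C | intermediate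
21 | pinacol borate of the syn-hydroxy ester from 12 and 20 (not isolated) | COC(=O)C(=C)[C@H](C/C=C(/C)[Si](C)(C)C)[C@@H](OB1OC(C)(C)C(C)(C)O1)/C=C(\C)CC[C@H](OC(C)=O)[C@@]2(C)CCC(OC)OO2 | intermediate
22 | (1S,4E)-1-[(3R)-6-methoxy-3-methyl-1,2-dioxan-3-yl]-4-methyl-5-{(2S,3S)-4-methylidene-5-oxo-3-[(2Z)-3-(trimethylsilyl)but-2-en-1-yl]oxolan-2-yl}pent-4-en-1-yl acetate | C=C1C(=O)O[C@@H](/C=C(\C)CC[C@H](OC(C)=O)[C@@]2(C)CCC(OC)OO2)[C@H]1C/C=C(/C)[Si](C)(C)C | intermediate
23 | cyclic peroxycarbenium triflate derived from 22 by loss of methoxide (not isolated) | C=C1C(=O)O[C@@H](/C=C(\C)CC[C@H](OC(C)=O)[C@@]2(C)CCC=[O+]O2)[C@H]1C/C=C(/C)[Si](C)(C)C.[O-]S(=O)(=O)C(F)(F)F | intermediate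
24 | denticulatolide | C=C1C(=O)O[C@H]2/C=C(\C)CC[C@H](OC(C)=O)[C@@]3(C)CC[C@H](OO3)/C(C)=C\C[C@@H]12 | target

Total step count: 17. Longest linear sequence: 11 steps (steps 1 to 9, 16 and 17).

Steps most likely to fail

1. Step 17 (ring closure).
What may go wrong: heterolytic O–O fragmentation of the peroxycarbenium ion, protodesilylation or oligomerisation may outrun the slow 14-membered closure.
Fallback (known reaction types only; the carbocycle is still the last ring to be closed): the CH(OO)–C(CH3)= bond is made before the ring is closed, and the ring is closed by olefin metathesis at the C(CH3)=CH bond.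
- The fallback sets out from 7. Iodine-catalysed transacetalisation in acetone gives the epoxy aldehyde F1.
- A Wittig reaction with isopropylidenetriphenylphosphorane restores the terminal prenyl alkene in (6S,7S)-6,7-epoxyfarnesyl acetate F2.
- A Schenck ene reaction (O2, tetraphenylporphyrin, light, CH2Cl2) at this alkene, the only electron-rich one, gives the secondary allylic hydroperoxide F3. It forms as both epimers, beside the tertiary regioisomer.
- Camphorsulfonic acid closes the dioxane by 6-exo opening of the epoxide at the tertiary carbon with inversion. The cis isomer, the isopropenyl dioxane alcohol F4, is then separated from its epimer.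
- The operations of steps 7 to 9 give the diol F5, the hydroxy enal F6 and the acetoxy enal F7.
- Union with 20 under the conditions of step 16 gives the silylated cis-lactone F8.
- Protodesilylation (CF3CO2H, CH2Cl2, 0 °C) gives the (E)-butenyl lactone F9.
- Ring-closing metathesis between the isopropenyl and the propenyl ends (second-generation Hoveyda–Grubbs catalyst, toluene, high dilution, 80 °C) comes back to the route at 24.
The price is the missing control at the dioxane CH and over the alkene geometry, so isomers have to be separated.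

2. Step 6 (perhydrolysis and dioxane closure).
What may go wrong:
- an acetal oxygen may take part in the opening of the activated epoxide (five-membered ether formation);
- partial ionisation at the tertiary carbon may erode the inversion;
- the secondary hydroxyl group may capture the acetal carbon in place of the hydroperoxide.
Fallback: the tertiary C–OO bond is made by a radical instead of an ionic process.
- The fallback sets out from 7. Al(OiPr)3 in hot toluene isomerises the epoxide to the allylic alcohol with a 1,1-disubstituted alkene and takes off the acetate at the same time. This gives the methylidene diol F10 with the carbinol configuration intact.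
- Mukaiyama–Isayama peroxidation (Co(thd)2, O2, Et3SiH, 1,2-dichloroethane) adds H and OOSiEt3 in the Markovnikov sense. This gives the triethylsilyl peroxide F11 as a pair of epimers at the quaternary carbon.
- PPTS in MeOH frees the hydroperoxide, which closes onto the acetal. After removal of the epimer the route is rejoined at 10.

3. Step 16 (fragment union).
What may go wrong: the ester group makes the boronate sluggish, so the catalysed pathway may not outrun the unselective background reaction (poor facial selectivity), or lactonisation may stall at the hydroxy ester.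
Fallback: stereocontrol by an auxiliary bound to boron instead of an external catalyst.
- The fallback sets out from 19. Borylation as in step 15, but with bis(pinanediolato)diboron (the enantiomer that later furnishes the (2S,3S)-lactone), gives the pinanediol allylboronate F12.
- F12 is heated with 12 in toluene without catalyst. The closed chair keeps the cis relationship and the chiral diol biases the aldehyde face.
- Acid-catalysed lactonisation rejoins the route at 22. The minor cis diastereomer is removed by chromatography, which is possible because 12 is a single enantiomer.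

Further compounds
F1 | step 17 | (2E)-3-methyl-5-[(2S,3S)-3-methyl-3-(3-oxopropyl)oxiran-2-yl]pent-2-en-1-yl acetate | CC(=O)OC/C=C(\C)CC[C@@H]1O[C@@]1(C)CCC=O
F2 | step 17 | (2E,6S,7S)-6,7-epoxy-6,7-dihydrofarnesyl acetate | CC(=O)OC/C=C(\C)CC[C@@H]1O[C@@]1(C)CCC=C(C)C
F3 | step 17 | (2E)-5-[(2S,3S)-3-(3-hydroperoxy-4-methylpent-4-en-1-yl)-3-methyloxiran-2-yl]-3-methylpent-2-en-1-yl acetate (epimers at the hydroperoxide carbon) | CC(=O)OC/C=C(\C)CC[C@@H]1O[C@@]1(C)CCC(OO)C(C)=C
F4 | step 17 | (2E,6S)-6-hydroxy-3-methyl-6-[(3R,6S)-3-methyl-6-(prop-1-en-2-yl)-1,2-dioxan-3-yl]hex-2-en-1-yl acetate | CC(=O)OC/C=C(\C)CC[C@H](O)[C@@]1(C)CC[C@H](OO1)C(C)=C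
F5 | step 17 | (2E,6S)-3-methyl-6-[(3R,6S)-3-methyl-6-(prop-1-en-2-yl)-1,2-dioxan-3-yl]hex-2-ene-1,6-diol | OC/C=C(\C)CC[C@H](O)[C@@]1(C)CC[C@H](OO1)C(C)=C
F6 | step 17 | (2E,6S)-6-hydroxy-3-methyl-6-[(3R,6S)-3-methyl-6-(prop-1-en-2-yl)-1,2-dioxan-3-yl]hex-2-enal | O=C/C=C(\C)CC[C@H](O)[C@@]1(C)CC[C@H](OO1)C(C)=C
F7 | step 17 | (1S,4E)-4-methyl-1-[(3R,6S)-3-methyl-6-(prop-1-en-2-yl)-1,2-dioxan-3-yl]-6-oxohex-4-en-1-yl acetate | O=C/C=C(\C)CC[C@H](OC(C)=O)[C@@]1(C)CC[C@H](OO1)C(C)=C
F8 | step 17 | cis-(2S,3S)-α-methylene-γ-butyrolactone carrying the isopropenyl dioxane side chain at C2 and the (2Z)-3-(trimethylsilyl)but-2-en-1-yl group at C3 | C=C1C(=O)O[C@@H](/C=C(\C)CC[C@H](OC(C)=O)[C@@]2(C)CC[C@H](OO2)C(C)=C)[C@H]1C/C=C(/C)[Si](C)(C)C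
F9 | step 17 | the same lactone with an (2E)-but-2-en-1-yl group at C3 | C=C1C(=O)O[C@@H](/C=C(\C)CC[C@H](OC(C)=O)[C@@]2(C)CC[C@H](OO2)C(C)=C)[C@H]1C/C=C/C
F10 | step 6 | (2E,6S)-10,10-dimethoxy-3-methyl-7-methylidenedec-2-ene-1,6-diol | OC/C=C(\C)CC[C@H](O)C(=C)CCC(OC)OC
F11 | step 6 | (2E,6S)-10,10-dimethoxy-3,7-dimethyl-7-(triethylsilylperoxy)dec-2-ene-1,6-diol (epimers at C7) | OC/C=C(\C)CC[C@H](O)C(C)(OO[Si](CC)(CC)CC)CCC(OC)OC
F12 | step 16 | pinanediol ester analogue of 20 (diol drawn without its configuration) | COC(=O)/C(CB1OC2CC3CC(C3(C)C)C2(C)O1)=C/C/C=C(/C)[Si](C)(C)C
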